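Assumption: the 3E/3Z mixture of acid 10 is used as such (that alkene is re-formed in step 5), and the chiral acid catalyst of step 5 is made by its published route and not counted as a step.

**Retrosynthetic overview**
1. Target 18 ⇐ alcohol 17 ⇐ acid 15: final acetylation and a chemoselective CO2H → CH2OH reduction.
2. 15 ⇐ enoic acid 11 + furan-2(5H)-one 12 + an electrophilic oxygen: a three-component dienediolate α-Michael addition / enolate hydroxylation; the lactone ring is bought intact and the 1,1-disubstituted alkene appears by deconjugation.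
3. 11 ⇐ acyclic triene acid 10: one asymmetric proton-initiated cation–olefin bicyclisation closes the six-membered ring first and the five-membered ring second in the same operation, setting C1, C3a and C7a.
4. 10 ⇐ aldehyde 6 + β-carboxy ylide from crotonic acid (Wittig); 6 ⇐ geranyl bromide + acetonitrile.

**Route**

Step 1
Reactants: 1 geranyl bromide [(2E)-1-bromo-3,7-dimethylocta-2,6-diene]; 2 acetonitrile
Product: 4 (4E)-5,9-dimethyldeca-4,8-dienenitrile, via lithioacetonitrile 3 (not isolated)
Conditions: 2 (3 equiv), LiN(i-Pr)2 (3 equiv), THF, −78 °C; then 1, −78 → −20 °C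
Reagents that add atoms: none
Why: SN2 alkylation of lithioacetonitrile at the primary allylic bromide adds the two-carbon unit without touching the (E)-trisubstituted alkene, and no stereocentre is formed.

Step 2
Reactants: 4 (4E)-5,9-dimethyldeca-4,8-dienenitrile
Product: 6 (4E)-5,9-dimethyldeca-4,8-dienal, via N-aluminio imine 5 (not isolated)
Conditions: i-Bu2AlH (1.2 equiv), CH2Cl2, −78 °C; then 1 M HCl, 0 °C
Reagents that add atoms: water, O
Why: Partial reduction of the nitrile by i-Bu2AlH stops at the N-aluminio imine, which hydrolyses to the aldehyde on work-up (nitrile-to-aldehyde reduction).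

Step 3
Reactants: 7 crotonic acid [(2E)-but-2-enoic acid]
Product: 8 (1-carboxypropan-2-yl)triphenylphosphonium bromide (racemic)
Conditions: Ph3P·HBr (1.0 equiv), MeCN, reflux, 24 h
Reagents that add atoms: triphenylphosphine hydrobromide, Br.c1ccc(cc1)P(c1ccccc1)c1ccccc1
Why: Phospha-Michael addition of triphenylphosphine to the protonated enoic acid gives the β-phosphonio acid, as in the known preparation of (2-carboxyethyl)triphenylphosphonium bromide from acrylic acid; the new stereocentre is racemic and is destroyed in step 4.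

Step 4
Reactants: 6 (4E)-5,9-dimethyldeca-4,8-dienal; 8 (1-carboxypropan-2-yl)triphenylphosphonium bromide
Product: 10 (7E)-3,8,12-trimethyltrideca-3,7,11-trienoic acid (3E/3Z mixture), via carboxylate ylide 9 (not isolated)
Conditions: 8 (1.3 equiv), NaN(SiMe3)2 (2.6 equiv), THF, −78 → 0 °C; then 6, −78 °C → rt; 1 M HCl
Reagents that add atoms: none
Why: Wittig olefination with the non-stabilised ylide, whose carboxylate form prevents α-deprotonation and loss of phosphine, gives the β,γ-unsaturated acid; the C3=C4 geometry is not controlled and does not matter because C3 is re-formed as an alkene carbon in step 5.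

Step 5
Reactants: 10 (7E)-3,8,12-trimethyltrideca-3,7,11-trienoic acid
Product: 11 (2E)-3-[(1R,3aS,7aS)-4,4,7a-trimethyloctahydro-1H-inden-1-yl]but-2-enoic acid
Conditions: chiral imidodiphosphorimidate Brønsted acid (IDPi; two 3,3'-bis[3,5-bis(trifluoromethyl)phenyl]-BINOL units, P=NSO2CF3 groups; the enantiomer giving the 3aS,7aS series) 5 mol%, (CF3)3COH, 0 °C, 48 h
Reagents that add atoms: none
Why: Proposed new method: the confined chiral acid protonates the terminal trisubstituted alkene (C11) and the chain, folded chair-like about the 7E alkene, closes the six-membered ring (C12–C7) and then the five-membered ring by 5-exo attack of C4 on the developing C8 cation, antiperiplanar addition across the E alkene giving the trans ring fusion, the pseudo-equatorial terminating alkene placing C1 cis to the angular methyl and the catalyst pocket fixing the absolute sense, after which loss of the acidified C2–H gives the conjugated E acid that is no longer protonated; closest known reaction type is the IDPi-catalysed asymmetric proton-initiated polyene cyclisation of homofarnesol to ambroxide (cation–olefin bicyclisation).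

Step 6
Reactants: 11 (2E)-3-[(1R,3aS,7aS)-4,4,7a-trimethyloctahydro-1H-inden-1-yl]but-2-enoic acid; 12 furan-2(5H)-one
Product: 15 (2R)-2-[(3R,4S)-4-hydroxy-5-oxooxolan-3-yl]-3-[(1R,3aS,7aS)-4,4,7a-trimethyloctahydro-1H-inden-1-yl]but-3-enoic acid, via dienediolate 13 (not isolated), via lactone enolate 14 (not isolated)
Conditions: LiN(i-Pr)2 (2.2 equiv), THF–DMPU, −78 → 0 °C; 12 (1.2 equiv), −78 °C; then 2-(phenylsulfonyl)-3-phenyloxaziridine (1.5 equiv), −78 °C; 1 M HCl
Reagents that add atoms: 2-(phenylsulfonyl)-3-phenyloxaziridine, O=S(=O)(c1ccccc1)N1OC1c1ccccc1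
Why: γ-Deprotonation of the lithium carboxylate at the methyl group cis to it gives the s-cis dienediolate, whose kinetic α-carbon Michael addition to 12 moves the alkene into the exo-methylene position and is expected to set C2 by attack anti to the quaternary C7a (ring C1–H eclipsing the C=CH2 bond) and oxolane C3 through a lithium-bridged synclinal transition state with the small C2–H over the lactone ring, after which the Davis oxaziridine hydroxylates the lactone enolate anti to the new C3 substituent to give the trans α-hydroxy lactone (dienolate α-Michael addition / Davis enolate oxidation).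

Step 7
Reactants: 15 (2R)-2-[(3R,4S)-4-hydroxy-5-oxooxolan-3-yl]-3-[(1R,3aS,7aS)-4,4,7a-trimethyloctahydro-1H-inden-1-yl]but-3-enoic acid
Product: 17 (3S,4R)-3-hydroxy-4-[(2R)-1-hydroxy-3-[(1R,3aS,7aS)-4,4,7a-trimethyloctahydro-1H-inden-1-yl]but-3-en-2-yl]oxolan-2-one, via mixed anhydride 16 (not isolated)
Conditions: i-BuOCOCl (1.1 equiv), N-methylmorpholine (1.1 equiv), THF, −15 °C; then NaBH4 (2 equiv), H2O, 0 °C, 15 min
Reagents that add atoms: none
Why: Activation as the mixed carbonic anhydride lets NaBH4 reduce only that carboxyl to the primary alcohol while the γ-lactone and the alkene are inert in the short reaction time (mixed-anhydride/borohydride reduction), and the trans-disposed ring hydroxyl cannot lactonise onto the activated carboxyl; no stereocentre changes.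

Step 8
Reactants: 17 (3S,4R)-3-hydroxy-4-[(2R)-1-hydroxy-3-[(1R,3aS,7aS)-4,4,7a-trimethyloctahydro-1H-inden-1-yl]but-3-en-2-yl]oxolan-2-one
Product: 18 [(2R)-2-[(3R,4S)-4-hydroxy-5-oxooxolan-3-yl]-3-[(1R,3aS,7aS)-4,4,7a-trimethyloctahydro-1H-inden-1-yl]but-3-en-1-yl] acetate (CNP0252518.2)
Conditions: AcCl (1.05 equiv), 2,4,6-collidine (2 equiv), CH2Cl2, −78 °C
Reagents that add atoms: acetyl chloride, CC(=O)Cl
Why: Kinetically selective acylation of the unhindered primary alcohol over the hindered, electron-poor α-hydroxy-lactone alcohol gives the monoacetate (chemoselective O-acetylation); no stereocentre changes.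

**Compound list**
1 | geranyl bromide, (2E)-1-bromo-3,7-dimethylocta-2,6-diene | CC(C)=CCC/C(C)=C/CBr | starting material
2 | acetonitrile | CC#N | starting material
3 | lithioacetonitrile (LiCH2CN) | [Li+].[CH2-]C#N | intermediate
4 | (4E)-5,9-dimethyldeca-4,8-dienenitrile | CC(C)=CCC/C(C)=C/CCC#N | intermediate
5 | (4E)-N-(diisobutylalumanyl)-5,9-dimethyldeca-4,8-dien-1-imine | CC(C)=CCC/C(C)=C/CCC=N[Al](CC(C)C)CC(C)C | intermediate
6 | (4E)-5,9-dimethyldeca-4,8-dienal | CC(C)=CCC/C(C)=C/CCC=O | intermediate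
7 | crotonic acid, (2E)-but-2-enoic acid | C/C=C/C(=O)O | starting material
8 | (1-carboxypropan-2-yl)triphenylphosphonium bromide, racemic | CC(CC(=O)O)[P+](c1ccccc1)(c1ccccc1)c1ccccc1.[Br-] | intermediate
9 | sodium 3-(triphenyl-λ5-phosphanylidene)butanoate | CC(CC(=O)[O-])=P(c1ccccc1)(c1ccccc1)c1ccccc1.[Na+] | intermediate
10 | (7E)-3,8,12-trimethyltrideca-3,7,11-trienoic acid, 3E/3Z mixture (C3=C4 geometry left open in the SMILES) | CC(C)=CCC/C(C)=C/CCC=C(C)CC(=O)O | intermediate
11 | (2E)-3-[(1R,3aS,7aS)-4,4,7a-trimethyloctahydro-1H-inden-1-yl]but-2-enoic acid | C/C(=C\C(=O)O)[C@H]1CC[C@H]2C(C)(C)CCC[C@]12C | intermediate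
12 | furan-2(5H)-one | O=C1OCC=C1 | starting material
13 | dilithium 3-[(1R,3aS,7aS)-4,4,7a-trimethyloctahydro-1H-inden-1-yl]buta-1,3-diene-1,1-bis(olate) | C=C(C=C([O-])[O-])[C@H]1CC[C@H]2C(C)(C)CCC[C@]12C.[Li+].[Li+] | intermediate
14 | dilithium salt (carboxylate and lactone enolate) of the Michael adduct, configured at C2 and ring C3 as in 15 | C=C([C@H]1CC[C@H]2C(C)(C)CCC[C@]12C)[C@H](C(=O)[O-])[C@@H]1COC([O-])=C1.[Li+].[Li+] | intermediate
15 | (2R)-2-[(3R,4S)-4-hydroxy-5-oxooxolan-3-yl]-3-[(1R,3aS,7aS)-4,4,7a-trimethyloctahydro-1H-inden-1-yl]but-3-enoic acid | C=C([C@H]1CC[C@H]2C(C)(C)CCC[C@]12C)[C@H](C(=O)O)[C@@H]1COC(=O)[C@H]1O | intermediate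
16 | mixed isobutyl carbonic anhydride of 15 | C=C([C@H]1CC[C@H]2C(C)(C)CCC[C@]12C)[C@H](C(=O)OC(=O)OCC(C)C)[C@@H]1COC(=O)[C@H]1O | intermediate
17 | (3S,4R)-3-hydroxy-4-[(2R)-1-hydroxy-3-[(1R,3aS,7aS)-4,4,7a-trimethyloctahydro-1H-inden-1-yl]but-3-en-2-yl]oxolan-2-one | C=C([C@H]1CC[C@H]2C(C)(C)CCC[C@]12C)[C@H](CO)[C@@H]1COC(=O)[C@H]1O | intermediate
18 | [(2R)-2-[(3R,4S)-4-hydroxy-5-oxooxolan-3-yl]-3-[(1R,3aS,7aS)-4,4,7a-trimethyloctahydro-1H-inden-1-yl]but-3-en-1-yl] acetate | C=C([C@H]1CC[C@H]2C(C)(C)CCC[C@]12C)[C@H](COC(C)=O)[C@@H]1COC(=O)[C@H]1O | target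

**Step count**
Total: 8 steps. Longest linear sequence: 7 steps (steps 1, 2, 4, 5, 6, 7, 8; 1 → 4 → 6 → 10 → 11 → 15 → 17 → 18).

**Three steps most likely to fail**

Step 5 (asymmetric bicyclisation). Risks are low enantioselectivity with an elimination-terminated substrate, monocyclic by-products from protonation of an internal alkene, and proton loss away from C2. The fallback sets out from 10 and comes back at 11. Acid 10 is cyclised without asymmetric induction with ClSO3H in 2-nitropropane at −78 °C, which gives 11 together with its enantiomer (2E)-3-[(1S,3aR,7aR)-4,4,7a-trimethyloctahydro-1H-inden-1-yl]but-2-enoic acid F1. The racemate is resolved by crystallising the 1-phenylethylammonium salt of 11 F2 (the amine enantiomer that makes the salt of 11 the less soluble is chosen by trial), and 1 M HCl liberates 11.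

Step 6 (three-component coupling). Risks are γ- instead of α-attack of the dienediolate, deprotonation of 12 instead of addition, and only moderate substrate control at C2 and ring C3. The fallback sets out from 11 and comes back at 17. Acid 11 is converted (t-BuCOCl, Et3N; then the lithium salt of (R)-4-benzyloxazolidin-2-one) into the imide (4R)-4-benzyl-3-[(2E)-3-[(1R,3aS,7aS)-4,4,7a-trimethyloctahydro-1H-inden-1-yl]but-2-enoyl]-1,3-oxazolidin-2-one F3. Its sodium dienolate (NaN(SiMe3)2, THF, −78 °C) is added to 12 and hydroxylated with the same oxaziridine, now under auxiliary control of C2, to give the imide (4R)-4-benzyl-3-[(2R)-2-[(3R,4S)-4-hydroxy-5-oxooxolan-3-yl]-3-[(1R,3aS,7aS)-4,4,7a-trimethyloctahydro-1H-inden-1-yl]but-3-enoyl]-1,3-oxazolidin-2-one F4. NaBH4 in THF–H2O at 0 °C then cleaves the imide reductively to 17, so step 7 is not needed.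

Step 4 (Wittig with the hindered β-carboxy ylide, which also depends on the sluggish salt formation of step 3). The fallback sets out from 6 and comes back at 10. Isopropenylmagnesium bromide adds to 6 to give (6E)-2,7,11-trimethyldodeca-1,6,10-trien-3-ol F5. KH and Bu3SnCH2I give the stannylmethyl ether tributyl({[(6E)-2,7,11-trimethyldodeca-1,6,10-trien-3-yl]oxy}methyl)stannane F6. n-BuLi at −78 °C triggers the [2,3]-Wittig–Still rearrangement to (3Z,7E)-3,8,12-trimethyltrideca-3,7,11-trien-1-ol F7. TEMPO/PhI(OAc)2 in MeCN–H2O oxidises F7 to the 3Z isomer of 10.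

**Further compounds**
F1 | step 5 | (2E)-3-[(1S,3aR,7aR)-4,4,7a-trimethyloctahydro-1H-inden-1-yl]but-2-enoic acid | C/C(=C\C(=O)O)[C@@H]1CC[C@@H]2C(C)(C)CCC[C@@]12C
F2 | step 5 | 1-phenylethylammonium (2E)-3-[(1R,3aS,7aS)-4,4,7a-trimethyloctahydro-1H-inden-1-yl]but-2-enoate (one amine enantiomer, drawn without its configuration) | C/C(=C\C(=O)[O-])[C@H]1CC[C@H]2C(C)(C)CCC[C@]12C.CC([NH3+])c1ccccc1
F3 | step 6 | (4R)-4-benzyl-3-[(2E)-3-[(1R,3aS,7aS)-4,4,7a-trimethyloctahydro-1H-inden-1-yl]but-2-enoyl]-1,3-oxazolidin-2-one | C/C(=C\C(=O)N1[C@H](Cc2ccccc2)COC1=O)[C@H]1CC[C@H]2C(C)(C)CCC[C@]12C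
F4 | step 6 | (4R)-4-benzyl-3-[(2R)-2-[(3R,4S)-4-hydroxy-5-oxooxolan-3-yl]-3-[(1R,3aS,7aS)-4,4,7a-trimethyloctahydro-1H-inden-1-yl]but-3-enoyl]-1,3-oxazolidin-2-one | C=C([C@H]1CC[C@H]2C(C)(C)CCC[C@]12C)[C@H](C(=O)N1[C@H](Cc2ccccc2)COC1=O)[C@@H]1COC(=O)[C@H]1O
F5 | step 4 | (6E)-2,7,11-trimethyldodeca-1,6,10-trien-3-ol, racemic | CC(C)=CCC/C(C)=C/CCC(O)C(C)=C
F6 | step 4 | tributyl({[(6E)-2,7,11-trimethyldodeca-1,6,10-trien-3-yl]oxy}methyl)stannane, racemic | CC(C)=CCC/C(C)=C/CCC(OC[Sn](CCCC)(CCCC)CCCC)C(C)=C
F7 | step 4 | (3Z,7E)-3,8,12-trimethyltrideca-3,7,11-trien-1-ol | CC(C)=CCC/C(C)=C/CC/C=C(/C)CCO
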